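- I began with the balance.

| flask | Q | E | remark | time |
|---|---|---|---|---|
| maple | 0.31 M | 1.8 equiv | run made earlier |  |
| flask | 0.62 M | 1.80 equiv |  | 40 min |

maple run (percent of the Q charged)

| time / min | D / % | Q / % |
|---|---|---|
| 0.833 | 5.2 | 54.8 |
| 1.50 | 10.0 | 45.0 |
| 2.50 | 18.6 | 34.9 |
| 3.00 | 24.9 | 30.6 |
| 4.00 | 29.7 | 22.3 |

(each reading ± 1 percentage point)

- solid, in amounts per volume of the solution: Q
- at the start none of Q is in solution

1. the D standing at 40 min, as a percentage of the Q charged
2. the change that raises the amount of D at 40 min, in percent of the Q charged most ("none" if none brings more than 2 percentage points) (gamma / epsilon / alpha / none)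
3. amount of D at 40 min, in percent of the Q charged, after epsilon

- gamma: doubling the solubility of Q, all else as stated
- epsilon: doubling the dissolution coefficient of Q, all else as stated
- alpha: doubling the amount of E, all else as stated

- At the last maple reading, the gap, meaning the charge less the Q and D read, in molarity (a mass-balance deficit), stood at 0.149 M.
- From 1.50 min to 4.00 min the maple gap moved by 3 percentage points of the charge, against a scatter of 1 point per reading, so I could not tell a flat gap from a slow climb.
- My bench rule for a slurry was that the solution stays saturated while solid stands, so the gap holds flat and D climbs on a straight line (pseudo-zero-order). On the maple line, D took 13.5 min per whole charge.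
- The flask has twice the maple Q and E. With the dissolved amount unchanged, the rate in molarity doubles, so I kept the same percentage line.
- I therefore committed, for the flask at 4.00 min, to D of 29.7%, a gap of 0.149 M, which is 24.0% of its charge, and Q of 46.3%.
- The border comes from a ratio: the flask charge is 4.17 gaps, so on this line its solid ends near 10.2 min, well before 40 min, and the rule stops there.
- The forecast gave 98% of D, 98.5% after epsilon, and none as the best change, taking the gap as something “which I read as dissolved Q”.
- The flask gave 81.1% of D, and 83.6% after epsilon. The best change was gamma, worth 11 points, against 5.4 points for alpha and 2.4 points for epsilon.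

    2 Q → G (k = 0.00148 M⁻¹ s⁻¹)
    E → J (k = 4.79 × 10⁻⁴ s⁻¹)
    Q ⇌ L, rate k3*(cs3 - [L]) while solid is left; crystals form when [L] > cs3 (solubility = 0.140 M, k = 0.0390 s⁻¹)
    L + E → D (k = 0.00723 M⁻¹ s⁻¹)

- At 4.00 min the flask held D at 28.9%, close to my line, but Q at 35.5%, so its gap was 0.221 M, more than the 0.149 M I had carried over, and it held L at 19.5% and G at 16.1%. In that flask, half of the dissolving was done by 2.98 min, earlier than half of the conversion of L and E into D at 5.78 min, and G stood at 18.3% at 40.0 min. In the neighbour flask with 0.720 equiv of E, the gap at 40.0 min was 0.327 M, again more than 0.149 M, with L at 22.5%, G at 30.2% and D at 46.2%.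

(The readings were computed for an exercise; noise was put on by code.)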